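**Retrosynthetic overview**

1. The target comes from MnO2 oxidation of an allylic tetraol, which comes from one LiAlH4 reduction of an epoxy (Z)-enoate; the C6 tertiary alcohol arises from epoxidation of a C5=C6 alkene directed by the C1 hydroxymethyl group, followed by hydride opening at C5.
2. The (Z)-enoate on C3 comes from an enol triflate, made by in-plane addition of methyllithium to a C3 ketene (from a hindered aryl ester); the 3-hydroxypropyl arm on C2 comes from lactol methylenation and hydroformylation.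
3. Feature used: in the cyclohexane C1–C6, the CH2OH on quaternary C1 and the three-carbon arm on C2 are cis on adjacent ring atoms, and C5–C6 can carry an alkene. This is the pattern of a cis-fused γ-lactone (C1–CH2–O–C7(=O)–C2) on a cyclohexene, so C1–C2 and C3–C4 are disconnected to a (Z)-dienyl ester of a fumaric acid mono-imide (intramolecular Diels–Alder).
4. Ring order: cyclohexene and γ-lactone form together in that cycloaddition, the only skeletal ring-forming step. The dienol comes from anti-carbomagnesiation of but-2-yn-1-ol with homofarnesylmagnesium bromide, iodination and Stille vinylation; the bromide from (2E,6E)-farnesol; the dienophile from mono-tert-butyl fumarate and (S)-4-benzyl-2-oxazolidinone.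

Key step: step 10

Conventions: ring atoms C1–C6 as above; C7 is the lactone carbonyl carbon, Cα the exocyclic carbon on C3. β is the ring face carrying the homofarnesyl chain at C1, α the opposite face. Homofarnesyl = (3E,7E)-4,8,12-trimethyltrideca-3,7,11-trien-1-yl; Ar = 2,6-di-tert-butyl-4-methylphenyl; TBS = tert-butyldimethylsilyl.
Remark: mono-tert-butyl fumarate is taken as a purchasable starting material, so the (E)-geometry of the dienophile is present from the outset.

**Step 1**
Reactants: 1 (2E,6E)-farnesol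
Product: 2 (2E,6E)-farnesal
Conditions: MnO2 (activated, excess), CH2Cl2, rt
Reagents that add atoms: none
Why: Allylic oxidation with MnO2 stops at the enal and keeps the (2E) geometry, the isolated trisubstituted alkenes being inert.

**Step 2**
Reactants: 2 (2E,6E)-farnesal
Product: 3 (3E,7E)-4,8,12-trimethyltrideca-1,3,7,11-tetraene
Conditions: Ph3PCH3Br, n-BuLi, THF, 0 °C to rt
Reagents that add atoms: methyltriphenylphosphonium bromide (as its ylide), C[P+](c1ccccc1)(c1ccccc1)c1ccccc1.[Br-]
Why: Wittig methylenation of the enal with the unstabilised ylide gives the terminal 1,3-diene without touching the existing (E)-alkenes.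

**Step 3**
Reactants: 3 (3E,7E)-4,8,12-trimethyltrideca-1,3,7,11-tetraene
Product: 5 (3E,7E)-homofarnesol, via B-homofarnesyl-9-BBN 4 (not isolated)
Conditions: 9-BBN, THF, 0 °C to rt; then NaOH, H2O2, 0 °C
Reagents that add atoms: hydrogen peroxide, OO
Why: Hydroboration–oxidation with the bulky 9-BBN is selective for the monosubstituted terminal alkene over the trisubstituted ones and places boron, then oxygen, on the terminal carbon (anti-Markovnikov).

**Step 4**
Reactants: 5 (3E,7E)-homofarnesol
Product: 6 (3E,7E)-homofarnesyl bromide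
Conditions: CBr4, PPh3, CH2Cl2, 0 °C
Reagents that add atoms: tetrabromomethane, BrC(Br)(Br)Br
Why: Appel bromination converts the primary homoallylic alcohol into the bromide by SN2 displacement of an alkoxyphosphonium ion under neutral conditions that leave the polyene untouched.

**Step 5**
Reactants: 6 (3E,7E)-homofarnesyl bromide; 7 but-2-yn-1-ol
Product: 10 (2Z)-3-iodo-2-homofarnesylbut-2-en-1-ol (iodine cis to CH2OH), via homofarnesylmagnesium bromide 8 (not isolated), via cyclic vinylmagnesium alkoxide 9 (not isolated)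
Conditions: Mg, THF, 40 °C (6 to 8); 7 (1.3 equiv), MeMgCl (1.3 equiv), THF, 0 °C; then 8, CuI (10 mol%), THF, reflux; then I2, −30 °C to rt
Reagents that add atoms: iodine, II
Why: In this CuI-catalysed anti-carbomagnesiation of a propargylic magnesium alkoxide the Grignard carbon adds to the alkyne carbon next to CH2O while magnesium goes to the distal carbon inside a five-membered O–Mg chelate, so iodinolysis with retention puts iodine cis to CH2OH and the homofarnesyl chain cis to the methyl group.

**Step 6**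
Reactants: 10 (2Z)-3-iodo-2-homofarnesylbut-2-en-1-ol
Product: 11 (2Z)-3-methyl-2-homofarnesylpenta-2,4-dien-1-ol (vinyl cis to CH2OH)
Conditions: CH2=CHSnBu3, Pd(PPh3)4 (5 mol%), CuI (10 mol%), CsF, DMF, 45 °C
Reagents that add atoms: tributyl(vinyl)stannane, C=C[Sn](CCCC)(CCCC)CCCC
Why: Stille cross-coupling replaces the vinylic iodide by vinyl with retention of the double-bond geometry, CuI and fluoride accelerating transmetalation at the hindered tetrasubstituted alkene.

**Step 7**
Reactants: 12 mono-tert-butyl fumarate; 13 (S)-4-benzyl-1,3-oxazolidin-2-one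
Product: 15 tert-butyl (E)-4-[(4S)-4-benzyl-2-oxo-1,3-oxazolidin-3-yl]-4-oxobut-2-enoate, via mixed pivalic anhydride 14 (not isolated)
Conditions: t-BuCOCl, Et3N, THF, −20 °C; then 13, LiCl, −20 °C to rt
Reagents that add atoms: none
Why: N-Acylation of the oxazolidinone through the pivalic mixed anhydride (LiCl/Et3N conditions) occurs at the less hindered fumaroyl carbonyl and keeps the (E)-alkene.

**Step 8**
Reactants: 15 tert-butyl fumarate imide
Product: 16 (E)-4-[(4S)-4-benzyl-2-oxo-1,3-oxazolidin-3-yl]-4-oxobut-2-enoic acid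
Conditions: CF3CO2H, CH2Cl2, 0 °C to rt
Reagents that add atoms: none
Why: Acidolysis of the tert-butyl ester (loss of isobutene) frees the carboxylic acid without affecting the imide.

**Step 9**
Reactants: 11 (2Z)-3-methyl-2-homofarnesylpenta-2,4-dien-1-ol; 16 fumaric acid mono-imide
Product: 17 (2Z)-3-methyl-2-homofarnesylpenta-2,4-dien-1-yl (E)-4-[(4S)-4-benzyl-2-oxo-1,3-oxazolidin-3-yl]-4-oxobut-2-enoate
Conditions: DCC, DMAP (5 mol%), CH2Cl2, 0 °C to rt
Reagents that add atoms: none
Why: Steglich esterification joins the allylic alcohol and the acid under neutral conditions at low temperature, so neither the (Z)-diene nor the fumarate isomerises.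

**Step 10**
Reactants: 17 (Z)-dienyl fumarate imide
Product: 18 cis-fused bicyclic lactone imide (cyclohexene with C5=C6 and CH3 on C6; C1 homofarnesyl β; lactone C1–CH2–O–C7(=O)–C2 on the α face; C2–H β; (4S)-4-benzyl-2-oxo-oxazolidine-3-carbonyl on C3 β)
Conditions: Me2AlCl (1.5 equiv), CH2Cl2 (0.01 M), −40 to 0 °C
Reagents that add atoms: none
Why: Me2AlCl in excess binds both imide carbonyls as a cationic chelate, holds the acyl group s-cis and lowers the fumarate LUMO, and the (Z)-dienyl ester then undergoes a concerted, asynchronous, suprafacial [4+2] cycloaddition (type 1 intramolecular Diels–Alder) in which the diene C4=C5–C6=C1 adds across C2=C3. The closest known reaction types are the thermal intramolecular Diels–Alder of 2,4-dienyl fumarates to bicyclic γ-lactones and the Me2AlCl-promoted Diels–Alder of N-enoyl oxazolidinones. The cyclohexene closes by formation of the C1–C2 and C3–C4 bonds, and the five-membered lactone closes in the same event through the C1–C2 bond, the three-atom ester tether reaching from the inside (Z) position of C1 to the exo position of C2. C1 and C2 are set cis because a tether on the inside position cannot span a trans ring fusion, C3 is set trans to C7 by the (E)-geometry of the dienophile (imide endo), and the absolute configuration of all three follows from addition to the face of the chelated imide opposite the benzyl group (the si face of the carbon α to the imide). The step needs facial selectivity and chemoselectivity for the tethered diene over the three chain alkenes: the rigid chelate should give the first, intramolecularity and the electron-rich trialkyl diene the second, while low temperature and a proton-scavenging alkylaluminium limit ionisation of the dienylic ester and 1,5-hydrogen shift of the (Z)-diene.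

**Step 11**
Reactants: 18 bicyclic lactone imide
Product: 19 lactone acid (as 18 with CO2H on C3, β)
Conditions: LiOH, H2O2, THF/H2O, 0 °C; Na2SO3; HCl to pH 3
Reagents that add atoms: hydrogen peroxide, OO
Why: Lithium hydroperoxide cleaves the exocyclic imide carbonyl selectively (standard oxazolidinone removal), the auxiliary is recovered, and any lactone that opens recloses on acidification.

**Step 12**
Reactants: 19 lactone acid
Product: 21 lactone aryl ester (as 19 with CO2Ar on C3), via acid chloride 20 (not isolated)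
Conditions: Me2C=C(Cl)NMe2, CH2Cl2, 0 °C to rt; then ArOLi (from ArOH, n-BuLi), THF, 0 °C to rt
Reagents that add atoms: 2,6-di-tert-butyl-4-methylphenol (as its lithium salt), Cc1cc(C(C)(C)C)c(O)c(C(C)(C)C)c1
Why: Neutral acid chloride formation with the chloroenamine and O-acylation of the hindered lithium phenoxide give the aryl ester, whose flanking tert-butyl groups shield the carbonyl from the hydride and ylide reagents that follow and which later serves as the ketene precursor.

**Step 13**
Reactants: 21 lactone aryl ester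
Product: 22 lactol (as 21 with C7 as CH(OH); both anomers)
Conditions: i-Bu2AlH (1.2 equiv), CH2Cl2, −78 °C
Reagents that add atoms: none
Why: Partial reduction of the γ-lactone with i-Bu2AlH at −78 °C stops at the aluminium hemiacetal, whereas the sterically shielded aryl ester should not react.

**Step 14**
Reactants: 22 lactol
Product: 23 vinyl alcohol (C1: CH2OH α and homofarnesyl β; C2: vinyl α; C3: CO2Ar β; C5=C6)
Conditions: Ph3PCH3Br, KN(SiMe3)2, THF, 0 °C to rt
Reagents that add atoms: methyltriphenylphosphonium bromide (as its ylide), C[P+](c1ccccc1)(c1ccccc1)c1ccccc1.[Br-]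
Why: Wittig methylenation of the ring-opened hydroxy aldehyde form of the lactol gives the vinyl group and frees the C1 hydroxymethyl group, the unstabilised ylide reacting faster than the aldehyde can epimerise at C2.

**Step 15**
Reactants: 23 vinyl alcohol
Product: 25 diol (as 23 with 3-hydroxypropyl on C2), via linear aldehyde 24 (not isolated)
Conditions: Rh(acac)(CO)2 (2 mol%), Xantphos (4 mol%), CO/H2 (1:1, 20 bar), toluene, 70 °C; then NaBH4, MeOH, 0 °C
Reagents that add atoms: carbon monoxide, [C-]#[O+]
Why: Rhodium/Xantphos hydroformylation adds H and CHO across the monosubstituted alkene only, with linear selectivity enforced by the wide-bite-angle ligand and the neighbouring quaternary centre, and borohydride reduces the aldehyde to the primary alcohol.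

**Step 16**
Reactants: 25 diol
Product: 26 bis-TBS ether of 25
Conditions: TBSOTf, 2,6-lutidine, CH2Cl2, −78 to 0 °C
Reagents that add atoms: tert-butyldimethylsilyl trifluoromethanesulfonate, CC(C)(C)[Si](C)(C)OS(=O)(=O)C(F)(F)F
Why: Silylation of both primary alcohols with the silyl triflate removes the acidic protons and the nucleophilic oxygens before the organolithium step.

**Step 17**
Reactants: 26 bis-TBS aryl ester
Product: 30 (Z)-enol triflate (C3=Cα(CH3)OTf with OTf cis to C2), via lithium ester enolate 27 (not isolated), via ketene 28 (not isolated), via lithium (Z)-enolate 29 (not isolated)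
Conditions: n-BuLi (1.05 equiv), THF, −78 °C; MeLi (1.5 equiv), −78 to 0 °C; then Comins' reagent, −78 to 0 °C
Reagents that add atoms: methyllithium, [Li]C; N-(5-chloropyridin-2-yl)bis(trifluoromethanesulfonimide), O=S(=O)(N(c1ccc(Cl)cn1)S(=O)(=O)C(F)(F)F)C(F)(F)F
Why: The hindered aryl ester enolate loses lithium aryloxide on warming to give the ketene, methyllithium (already present) adds to the ketene carbonyl in the plane of the ring substituents from the side of the C4 methylene and away from the substituted C2, so the enolate oxygen, and after O-sulfonylation the triflate, should sit cis to C2 (in-plane addition of organolithiums to unsymmetrical ketenes, then enolate triflation).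

**Step 18**
Reactants: 30 (Z)-enol triflate
Product: 31 methyl (Z)-enoate (C3=Cα(CH3)CO2Me with CO2Me cis to C2; bis-TBS)
Conditions: Pd(OAc)2 (10 mol%), dppp (12 mol%), CO (1 atm), MeOH, Et3N, DMF, 60 °C
Reagents that add atoms: carbon monoxide, [C-]#[O+]; methanol, CO
Why: Palladium-catalysed alkoxycarbonylation (oxidative addition, CO insertion, methanolysis) replaces the triflate by CO2Me with retention of the alkene geometry.

**Step 19**
Reactants: 31 methyl (Z)-enoate
Product: 32 diol enoate (31 without the silyl groups)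
Conditions: HF·pyridine, pyridine, THF, 0 °C to rt
Reagents that add atoms: none
Why: Fluoride-mediated desilylation frees both primary alcohols under buffered conditions that leave the enoate and the polyene untouched.

**Step 20**
Reactants: 32 diol enoate
Product: 33 epoxy diol enoate (C5–C6 epoxide on the α face, cis to C1–CH2OH)
Conditions: VO(acac)2 (5 mol%), t-BuOOH, CH2Cl2, 0 °C to rt
Reagents that add atoms: tert-butyl hydroperoxide, CC(C)(C)OO
Why: In this vanadium-catalysed hydroxyl-directed epoxidation the vanadate ester of the homoallylic C1–CH2OH delivers the peroxide oxygen to the C5=C6 alkene on its own (α) face, while the undirected chain alkenes and the electron-poor enoate alkene should stay untouched, which sets C5 and C6.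

**Step 21**
Reactants: 33 epoxy diol enoate
Product: 34 tetraol (C6: OH α and CH3 β; Cα–CH2OH cis to C2)
Conditions: LiAlH4, THF, 0 °C to reflux
Reagents that add atoms: none
Why: Hydride opens the trisubstituted epoxide by SN2 attack at the less substituted C5, leaving the C6–O bond and hence the tertiary alcohol cis to CH2OH, and reduces the conjugated ester by 1,2-addition to the allylic alcohol.

**Step 22**
Reactants: 34 tetraol
Product: 35 CNP0284886.1, (2Z)-2-[(2R,3S,4S)-4-hydroxy-3-(hydroxymethyl)-2-(3-hydroxypropyl)-4-methyl-3-homofarnesylcyclohexylidene]propanal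
Conditions: MnO2 (activated, excess), CH2Cl2, rt
Reagents that add atoms: none
Why: Allylic oxidation with MnO2 converts only the allylic primary alcohol into the enal without change of alkene geometry and leaves the two saturated primary alcohols and the tertiary alcohol.

**Compound list**

1 | (2E,6E)-farnesol | CC(C)=CCC/C(C)=C/CC/C(C)=C/CO | starting material
2 | (2E,6E)-farnesal | CC(C)=CCC/C(C)=C/CC/C(C)=C/C=O | intermediate
3 | (3E,7E)-4,8,12-trimethyltrideca-1,3,7,11-tetraene | CC(C)=CCC/C(C)=C/CC/C(C)=C/C=C | intermediate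
4 | B-homofarnesyl-9-borabicyclo[3.3.1]nonane | CC(C)=CCC/C(C)=C/CC/C(C)=C/CCB1C2CCCC1CCC2 | intermediate (not isolated)
5 | (3E,7E)-homofarnesol | CC(C)=CCC/C(C)=C/CC/C(C)=C/CCO | intermediate
6 | (3E,7E)-homofarnesyl bromide | CC(C)=CCC/C(C)=C/CC/C(C)=C/CCBr | intermediate
7 | but-2-yn-1-ol | CC#CCO | starting material
8 | homofarnesylmagnesium bromide | CC(C)=CCC/C(C)=C/CC/C(C)=C/CC[Mg]Br | intermediate (not isolated)
9 | cyclic vinylmagnesium alkoxide (4-homofarnesyl-3-methyl-2,5-dihydro-1,2-oxamagnesole) | CC(C)=CCC/C(C)=C/CC/C(C)=C/CCC1=C(C)[Mg]OC1 | intermediate (not isolated)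
10 | (2Z)-3-iodo-2-homofarnesylbut-2-en-1-ol | CC(C)=CCC/C(C)=C/CC/C(C)=C/CC/C(CO)=C(\C)I | intermediate
11 | (2Z)-3-methyl-2-homofarnesylpenta-2,4-dien-1-ol | CC(C)=CCC/C(C)=C/CC/C(C)=C/CC/C(CO)=C(\C)C=C | intermediate
12 | mono-tert-butyl fumarate | CC(C)(C)OC(=O)/C=C/C(=O)O | starting material
13 | (S)-4-benzyl-1,3-oxazolidin-2-one | O=C1OC[C@H](Cc2ccccc2)N1 | starting material
14 | mixed anhydride of 12 with pivalic acid | CC(C)(C)OC(=O)/C=C/C(=O)OC(=O)C(C)(C)C | intermediate (not isolated)
15 | tert-butyl (E)-4-[(4S)-4-benzyl-2-oxo-1,3-oxazolidin-3-yl]-4-oxobut-2-enoate | CC(C)(C)OC(=O)/C=C/C(=O)N1C(=O)OC[C@@H]1Cc1ccccc1 | intermediate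
16 | (E)-4-[(4S)-4-benzyl-2-oxo-1,3-oxazolidin-3-yl]-4-oxobut-2-enoic acid | O=C(O)/C=C/C(=O)N1C(=O)OC[C@@H]1Cc1ccccc1 | intermediate
17 | (Z)-dienyl fumarate imide (key-step precursor) | CC(C)=CCC/C(C)=C/CC/C(C)=C/CC/C(COC(=O)/C=C/C(=O)N1C(=O)OC[C@@H]1Cc1ccccc1)=C(\C)C=C | intermediate
18 | cis-fused bicyclic lactone imide (key-step product) | CC(C)=CCC/C(C)=C/CC/C(C)=C/CC[C@@]1(CO2)[C@H](C2=O)[C@@H](C(=O)N3C(=O)OC[C@@H]3Cc3ccccc3)CC=C1C | intermediate
19 | lactone acid | CC(C)=CCC/C(C)=C/CC/C(C)=C/CC[C@@]1(CO2)[C@H](C2=O)[C@@H](C(=O)O)CC=C1C | intermediate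
20 | lactone acid chloride | CC(C)=CCC/C(C)=C/CC/C(C)=C/CC[C@@]1(CO2)[C@H](C2=O)[C@@H](C(Cl)=O)CC=C1C | intermediate (not isolated)
21 | lactone 2,6-di-tert-butyl-4-methylphenyl ester | CC(C)=CCC/C(C)=C/CC/C(C)=C/CC[C@@]1(CO2)[C@H](C2=O)[C@@H](C(=O)Oc2c(C(C)(C)C)cc(C)cc2C(C)(C)C)CC=C1C | intermediate
22 | lactol aryl ester (both anomers) | CC(C)=CCC/C(C)=C/CC/C(C)=C/CC[C@@]1(CO2)[C@H](C2O)[C@@H](C(=O)Oc2c(C(C)(C)C)cc(C)cc2C(C)(C)C)CC=C1C | intermediate
23 | vinyl alcohol aryl ester | CC(C)=CCC/C(C)=C/CC/C(C)=C/CC[C@@]1(CO)[C@H](C=C)[C@@H](C(=O)Oc2c(C(C)(C)C)cc(C)cc2C(C)(C)C)CC=C1C | intermediate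
24 | linear aldehyde (3-oxopropyl on C2) | CC(C)=CCC/C(C)=C/CC/C(C)=C/CC[C@@]1(CO)[C@H](CCC=O)[C@@H](C(=O)Oc2c(C(C)(C)C)cc(C)cc2C(C)(C)C)CC=C1C | intermediate (not isolated)
25 | diol aryl ester | CC(C)=CCC/C(C)=C/CC/C(C)=C/CC[C@@]1(CO)[C@H](CCCO)[C@@H](C(=O)Oc2c(C(C)(C)C)cc(C)cc2C(C)(C)C)CC=C1C | intermediate
26 | bis-TBS aryl ester | CC(C)=CCC/C(C)=C/CC/C(C)=C/CC[C@@]1(CO[Si](C)(C)C(C)(C)C)[C@H](CCCO[Si](C)(C)C(C)(C)C)[C@@H](C(=O)Oc2c(C(C)(C)C)cc(C)cc2C(C)(C)C)CC=C1C | intermediate
27 | lithium ester enolate | CC(C)=CCC/C(C)=C/CC/C(C)=C/CC[C@@]1(CO[Si](C)(C)C(C)(C)C)[C@H](CCCO[Si](C)(C)C(C)(C)C)C(=C([O-])Oc2c(C(C)(C)C)cc(C)cc2C(C)(C)C)CC=C1C.[Li+] | intermediate (not isolated)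
28 | ketene (C3=C=O) | CC(C)=CCC/C(C)=C/CC/C(C)=C/CC[C@@]1(CO[Si](C)(C)C(C)(C)C)[C@H](CCCO[Si](C)(C)C(C)(C)C)C(=C=O)CC=C1C | intermediate (not isolated)
29 | lithium (Z)-enolate of the methyl ketone | CC(C)=CCC/C(C)=C/CC/C(C)=C/CC[C@@]1(CO[Si](C)(C)C(C)(C)C)[C@H](CCCO[Si](C)(C)C(C)(C)C)/C(=C(/C)[O-])CC=C1C.[Li+] | intermediate (not isolated)
30 | (Z)-enol triflate | CC(C)=CCC/C(C)=C/CC/C(C)=C/CC[C@@]1(CO[Si](C)(C)C(C)(C)C)[C@H](CCCO[Si](C)(C)C(C)(C)C)/C(=C(/C)OS(=O)(=O)C(F)(F)F)CC=C1C | intermediate
31 | methyl (Z)-enoate, bis-TBS | CC(C)=CCC/C(C)=C/CC/C(C)=C/CC[C@@]1(CO[Si](C)(C)C(C)(C)C)[C@H](CCCO[Si](C)(C)C(C)(C)C)/C(=C(/C)C(=O)OC)CC=C1C | intermediate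
32 | diol enoate | CC(C)=CCC/C(C)=C/CC/C(C)=C/CC[C@@]1(CO)[C@H](CCCO)/C(=C(/C)C(=O)OC)CC=C1C | intermediate
33 | epoxy diol enoate | CC(C)=CCC/C(C)=C/CC/C(C)=C/CC[C@@]1(CO)[C@H](CCCO)/C(=C(/C)C(=O)OC)C[C@@H]2O[C@]12C | intermediate
34 | tetraol | CC(C)=CCC/C(C)=C/CC/C(C)=C/CC[C@@]1(CO)[C@H](CCCO)/C(=C(/C)CO)CC[C@]1(C)O | intermediate
35 | CNP0284886.1 | CC(C)=CCC/C(C)=C/CC/C(C)=C/CC[C@@]1(CO)[C@H](CCCO)/C(=C(/C)C=O)CC[C@]1(C)O | target

**Step count and risks**

Total step count: 22. Longest linear sequence: 20 steps (steps 1–6 and 9–22).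

Steps most likely to fail:

Step 10. The aluminium Lewis acid may ionise the doubly allylic ester C–O bond and start cation-olefin reactions of the polyene. The cycloaddition may also be slow, because the tether pairs the hindered C1 terminus with the carbon β to the activated imide and the ester must adopt its less favoured s-cis rotamer; facial control by the chelate would then not be expressed. Fallback (from 11, back at 18): dienol 11 would be esterified (DCC, DMAP) with mono-methyl fumarate to the dienyl methyl fumarate F1, which would be cyclised thermally without Lewis acid (toluene, 120 °C, high dilution, radical inhibitor) to the racemic cis-fused lactone methyl ester F2. The same tether geometry enforces the cis fusion and the trans ester. LiOH followed by acidification would give the racemic lactone acid F3. F3 would be activated as its racemic pivalic mixed anhydride F4 (t-BuCOCl, Et3N) and coupled with 13 (LiCl) to give 18 and the diastereomeric imide F5, which would be separated by chromatography.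

Step 17. Deprotonation α to the hindered ester may be incomplete, or methyllithium may attack the ketene from the C2 side, which would erode the geometry of the tetrasubstituted alkene. Fallback (from 26, back at 30): the aryl ester of 26 would be reduced with LiAlH4 at rt to the primary alcohol F6 and oxidised (Dess–Martin periodinane, NaHCO3) to the aldehyde F7. MeMgBr would give the secondary alcohol F8 (both carbinol epimers), and a second Dess–Martin oxidation the methyl ketone F9. Thermodynamic silylation (Me3SiCl, NaI, Et3N, MeCN) would give the tetrasubstituted trimethylsilyl enol ether F10 as a geometric mixture. Methyllithium would then release the lithium enolates (29 together with the lithium (E)-enolate F11), which Comins' reagent would convert into 30 and the (E)-enol triflate F12; the two would be separated on silver nitrate-impregnated silica.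

Step 5. Carbometalation of the internal alkynol by a primary homoallylic Grignard reagent may be sluggish, with protonolysis and homocoupling of the reagent competing. Fallback (from 6, back at 11): bromide 6 would alkylate the sodium enolate of ethyl acetoacetate (NaH, NaI, THF/DMF, 60 °C) to give ethyl 2-homofarnesylacetoacetate F13. Chelation-controlled triflation (Tf2O, aqueous LiOH, toluene, 5 °C) would give the (Z)-enol triflate F14 with the triflate cis to the ester. Stille vinylation (CH2=CHSnBu3, Pd(PPh3)4, LiCl, THF, 65 °C) with retention would give the ethyl (2Z)-dienoate F15, and i-Bu2AlH (CH2Cl2, −78 °C) would reduce the ester to dienol 11.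

**Further compounds**

F1 | step 10 | (2Z)-3-methyl-2-homofarnesylpenta-2,4-dien-1-yl methyl fumarate | CC(C)=CCC/C(C)=C/CC/C(C)=C/CC/C(COC(=O)/C=C/C(=O)OC)=C(\C)C=C
F2 | step 10 | racemic cis-fused lactone methyl ester (both enantiomers) | CC(C)=CCC/C(C)=C/CC/C(C)=C/CC[C@@]1(CO2)[C@H](C2=O)[C@@H](C(=O)OC)CC=C1C.CC(C)=CCC/C(C)=C/CC/C(C)=C/CC[C@]1(CO2)[C@@H](C2=O)[C@H](C(=O)OC)CC=C1C
F3 | step 10 | racemic lactone acid (19 and its enantiomer) | CC(C)=CCC/C(C)=C/CC/C(C)=C/CC[C@@]1(CO2)[C@H](C2=O)[C@@H](C(=O)O)CC=C1C.CC(C)=CCC/C(C)=C/CC/C(C)=C/CC[C@]1(CO2)[C@@H](C2=O)[C@H](C(=O)O)CC=C1C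
F4 | step 10 | racemic pivalic mixed anhydride of F3 (both enantiomers) | CC(C)=CCC/C(C)=C/CC/C(C)=C/CC[C@@]1(CO2)[C@H](C2=O)[C@@H](C(=O)OC(=O)C(C)(C)C)CC=C1C.CC(C)=CCC/C(C)=C/CC/C(C)=C/CC[C@]1(CO2)[C@@H](C2=O)[C@H](C(=O)OC(=O)C(C)(C)C)CC=C1C
F5 | step 10 | diastereomer of 18 with the mirror-image bicyclic core | CC(C)=CCC/C(C)=C/CC/C(C)=C/CC[C@]1(CO2)[C@@H](C2=O)[C@H](C(=O)N3C(=O)OC[C@@H]3Cc3ccccc3)CC=C1C
F6 | step 17 | primary alcohol (CH2OH on C3, bis-TBS) | CC(C)=CCC/C(C)=C/CC/C(C)=C/CC[C@@]1(CO[Si](C)(C)C(C)(C)C)[C@H](CCCO[Si](C)(C)C(C)(C)C)[C@@H](CO)CC=C1C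
F7 | step 17 | aldehyde (CHO on C3, bis-TBS) | CC(C)=CCC/C(C)=C/CC/C(C)=C/CC[C@@]1(CO[Si](C)(C)C(C)(C)C)[C@H](CCCO[Si](C)(C)C(C)(C)C)[C@@H](C=O)CC=C1C
F8 | step 17 | secondary alcohol (1-hydroxyethyl on C3, both carbinol epimers) | CC(C)=CCC/C(C)=C/CC/C(C)=C/CC[C@@]1(CO[Si](C)(C)C(C)(C)C)[C@H](CCCO[Si](C)(C)C(C)(C)C)[C@@H](C(C)O)CC=C1C
F9 | step 17 | methyl ketone (acetyl on C3, bis-TBS) | CC(C)=CCC/C(C)=C/CC/C(C)=C/CC[C@@]1(CO[Si](C)(C)C(C)(C)C)[C@H](CCCO[Si](C)(C)C(C)(C)C)[C@@H](C(C)=O)CC=C1C
F10 | step 17 | tetrasubstituted trimethylsilyl enol ether (geometric mixture) | CC(C)=CCC/C(C)=C/CC/C(C)=C/CC[C@@]1(CO[Si](C)(C)C(C)(C)C)[C@H](CCCO[Si](C)(C)C(C)(C)C)C(=C(C)O[Si](C)(C)C)CC=C1C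
F11 | step 17 | lithium (E)-enolate of the methyl ketone | CC(C)=CCC/C(C)=C/CC/C(C)=C/CC[C@@]1(CO[Si](C)(C)C(C)(C)C)[C@H](CCCO[Si](C)(C)C(C)(C)C)/C(=C(\C)[O-])CC=C1C.[Li+]
F12 | step 17 | (E)-enol triflate | CC(C)=CCC/C(C)=C/CC/C(C)=C/CC[C@@]1(CO[Si](C)(C)C(C)(C)C)[C@H](CCCO[Si](C)(C)C(C)(C)C)/C(=C(\C)OS(=O)(=O)C(F)(F)F)CC=C1C
F13 | step 5 | ethyl 2-homofarnesylacetoacetate | CC(C)=CCC/C(C)=C/CC/C(C)=C/CCC(C(C)=O)C(=O)OCC
F14 | step 5 | ethyl (2Z)-2-homofarnesyl-3-(trifluoromethylsulfonyloxy)but-2-enoate | CC(C)=CCC/C(C)=C/CC/C(C)=C/CC/C(C(=O)OCC)=C(\C)OS(=O)(=O)C(F)(F)F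
F15 | step 5 | ethyl (2Z)-3-methyl-2-homofarnesylpenta-2,4-dienoate | CC(C)=CCC/C(C)=C/CC/C(C)=C/CC/C(C(=O)OCC)=C(\C)C=C
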